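## Numbering and conventions

Ring A is the benzene ring of the coumarin, ring B its pyranone ring, ring C the six-membered carbocycle on coumarin C3. Ring C locants are the same for every compound, aromatic precursors included: C1′ is bonded to coumarin C3, C2′ is the neighbouring CH, then C3′, C4′ (the carbinol carbon of the target), C5′ and C6′ (bonded to C1′).

Compounds: **1** 4-bromo-2,5-dimethoxyphenol; **2** 3-bromo-7-methoxycoumarin; **3** aryl pinacol boronate from 1; **4** biaryl phenol; **5** masked ortho-quinone (6,6-dimethoxycyclohexa-2,4-dienone); **6** borate ester of 7; **7** (R)-allyl carbinol; **8** (R)-prenyl carbinol; **9** keto ketal; **10** target.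

Assumption on materials: bromides 1 and 2 are taken as catalogue building blocks (each is otherwise one electrophilic bromination away from the parent phenol or coumarin).

Assumption on the sense of induction: in the diol-catalysed allylboration the quaternary ketal carbon C3′ of 5 is taken to play the part of the large substituent of an aryl methyl ketone; the diol enantiomer that gives the (R)-carbinol is chosen by trial.

## Analysis of the target

The target 10 is a 7-methoxycoumarin (rings A and B) carrying at C3 a cyclohex-2-ene-1,4-dione (ring C). In ring C, C1′=C2′ is the only alkene, C3′ and C6′ are ketones, C5′ is a methylene, and C4′ is a fully substituted carbinol carbon bearing OH and a 3-methylbut-2-enyl (prenyl) group. C4′ is the only stereocentre, (R). It has no neighbouring stereocentre to relay or correct its configuration, so it must be set by a reagent or catalyst on an achiral precursor. Ring C is formally the hydrate of a 2-aryl-5-prenyl-1,4-benzoquinone, and equally the keto tautomer of a dearomatised benzene oxygenated at C3′, C4′ and C6′. This is its weak point: the C4′ hydroxyl is β to the C6′ ketone, so base (E1cB through the C5′ enolate) or forcing acid expels water and gives the flat, achiral quinone. The α-ketol unit C3′/C4′ can also undergo 1,2-shifts or retro-aldol cleavage of C4′–C5′. Further liabilities are the acid- and oxidant-sensitive prenyl alkene, the ene-dione and the coumarin C3=C4 bond (Michael acceptors, reducible), and the lactone towards hydroxide. The difficulty is a quaternary oxygenated stereocentre between two carbonyl-bearing arms, four differently functionalised ring C positions (C3′ to C6′) to be told apart, and an end game that tolerates neither base nor strong acid.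

## Retrosynthetic reasoning

**10 ⇒ 8.** The C3′ and C6′ ketones are returned to a dimethyl ketal and a methyl enol ether. In this masked form ring C has no enolisable ketone, so the C4′ hydroxyl cannot be lost by elimination. The oxygen pattern of 8 is also recognisable as that of a dearomatised trioxygenated benzene. The forward reaction is a mild aqueous acid hydrolysis as the last step.

**8 ⇒ 7.** The isopropylidene terminus of the prenyl group is cut, leaving an allyl group. Enantioselective carbonyl allylation is well developed for the parent allyl group, whereas direct transfer of a linear prenyl group to a ketone has no dependable regiocontrol. The forward reaction is a cross-metathesis that touches only the terminal alkene.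

**7 ⇒ 5 (key disconnection).** The C4′–CH2 bond is cut, which turns C4′ into the only carbonyl carbon of the achiral, flat dienone 5. The cut is made here and not at the C4′–O bond because it reverses the usual polarity: C4′ becomes an electrophile that accepts the carbon chain, instead of a prenylated arene carbon that must be oxygenated. The gain is that no regiochemical choice remains and that the stereocentre and the quaternary C–C bond arise together. The ketal at C3′ masks the second carbonyl and provides the steric difference that a chiral catalyst can read. The forward reaction must add allyl 1,2 to the Si face of C4′.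

**5 ⇒ 4.** One C3′–O bond of the ketal is cut: 5 is the oxidative dearomatisation product of the 2-methoxyphenol 4 in an alcohol solvent. This single oxidation converts a flat arene into ring C with the oxygens at C3′, C4′ and C6′ already at the oxidation levels of the target. The para carbon C1′ is blocked by the coumarin, and the methoxy group on C3′ directs the incoming alkoxy group.

**4 ⇒ 1 + 2 (through 3).** The C1′–C3 bond between ring C and the coumarin is cut as a Suzuki–Miyaura coupling. Both halves are simple bromides, and the boron partner 3 is generated from 1 in the same flask.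

## Alternatives that were turned down

**Alternative 1:** (textbook) C4′–O bond formation on the pre-prenylated arene.
- Disconnection: the target is traced to the ortho-quinol methyl enol ether A2 and then to the phenol A1 (OH on C3′, prenyl on C4′, OMe on C6′).
- Forward key step: asymmetric hydroxylative phenol dearomatisation with a chiral pentavalent iodine reagent (or a chiral iodoarene with a terminal oxidant), delivering oxygen to C4′ of A1, then enol ether hydrolysis.
- Why turned down: A1 has a second, unsubstituted ortho carbon (C2′), and iodine-bound oxygen is transferred preferentially to the less hindered ortho position. The methoxy group para to the phenol (C6′) opens the competing demethylative oxidation across C3′/C6′, which ends at the quinone oxidation level without a stereocentre. Peracid co-oxidants attack the prenyl alkene, and ortho-quinols of type A2 dimerise by Diels–Alder reaction. A1 also needs its own prenylation sequence, so nothing is saved.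

**Alternative 2:** chiral pool plus construction of ring C from an acyclic chain.
- Disconnection: C1′=C2′ and the bonds from C3′ and C6′ to the two-carbon unit C1′/C2′ are cut, leading to a 2-hydroxy-2-prenylsuccinate equivalent A3.
- Forward key step: alkylation of the dioxolanone enolate of a chiral-pool 2-hydroxy-1,4-diacid with a prenyl halide, anti to the tert-butyl group (self-regeneration of the stereocentre), gives A3. Both carboxyl termini are then extended to the triketone A4, and an intramolecular aldol condensation closes ring C.
- Why turned down: the stereocentre is secure, but ring C must then be assembled carbon by carbon. The two carboxyl carbons have to be differentiated and an aryl 1,2-diketone installed. The ring-closing aldol condensation needs base in the presence of a tertiary β-hydroxy ketone that undergoes retro-aldol cleavage and elimination under exactly those conditions. The count is nine or more linear steps, against one oxidation that delivers ring C from an arene.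

**Alternative 3:** [3,3]-sigmatropic transfer of the prenyl group from C6′ to C4′.
- Disconnection: the C4′–CH2 bond is cut by an anionic oxy-Cope transform, giving the tertiary carbinol A6, which comes from the quinone monoketal A5 (carbonyl at C6′, ketal at C3′, protected oxygen on C4′).
- Forward key step: γ-addition of a prenyl-metal reagent to the C6′ carbonyl of A5 gives A6. Its alkoxide rearranges suprafacially, carrying the C6′ configuration to C4′ and releasing the C6′ ketone.
- Why turned down: the carbinol of A6 has two allylic termini. The shift through the aryl-substituted C1′=C2′ bond ends at the unsubstituted C2′, is helped by the aryl group at the central carbon and gives an aryl-conjugated enolate. The desired shift must form a quaternary, alkoxy-substituted centre, so the wrong regiochemistry is expected to win. The stereocentre of A6 would itself require an enantioselective ketone allylation that creates two adjacent quaternary carbons, so the stereochemical problem is moved, not solved. The tertiary ether on C4′ would finally have to be cleaved β to a ketone.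

Key step: step 3

## Route

Step 1
Reactants: 1 4-bromo-2,5-dimethoxyphenol; 2 3-bromo-7-methoxy-2H-chromen-2-one
Product: 4 3-(4-hydroxy-2,5-dimethoxyphenyl)-7-methoxy-2H-chromen-2-one, via aryl pinacol boronate 3 (not isolated)
Conditions: B2pin2 (1.1 equiv), KOAc (3 equiv), PdCl2(dppf) (3 mol%), 1,4-dioxane, 90 °C; then 2 (0.9 equiv), K3PO4 (aq., 3 equiv), 80 °C; work-up at pH 4–5
Reagents that add atoms: bis(pinacolato)diboron, CC1(C)OB(OC1(C)C)B1OC(C)(C)C(C)(C)O1 (its boron and pinacol atoms are held by 3 only; 4 contains atoms of 1 and 2 alone)
Why: Miyaura borylation of the aryl bromide followed in the same flask by Suzuki–Miyaura coupling with the activated vinylic bromide of 2; the free phenol is tolerated by acetate and phosphate bases, and a lactone opened by base recloses on mild acidification because the C3=C4 geometry is fixed. No stereocentre is formed.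

Step 2
Reactants: 4 3-(4-hydroxy-2,5-dimethoxyphenyl)-7-methoxy-2H-chromen-2-one
Product: 5 7-methoxy-3-(3,3,6-trimethoxy-4-oxocyclohexa-1,5-dien-1-yl)-2H-chromen-2-one
Conditions: PhI(OAc)2 (1.1 equiv), MeOH, 0 °C; product used without prolonged storage
Reagents that add atoms: methanol, CO
Why: Oxidative dearomatisation of a 2-methoxyphenol with a trivalent iodine reagent: ligand exchange at iodine, loss of iodobenzene and capture of the phenoxenium-type intermediate by methanol at the methoxy-bearing ortho carbon C3′, where the charge is best stabilised, should give the 6,6-dimethoxycyclohexa-2,4-dienone. The para carbon C1′ is blocked by the coumarin, and the C6′ methoxy and C1′ aryl groups should suppress Diels–Alder dimerisation; 5 is achiral.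

Step 3
Reactants: 5 7-methoxy-3-(3,3,6-trimethoxy-4-oxocyclohexa-1,5-dien-1-yl)-2H-chromen-2-one
Product: 7 3-[(4R)-4-hydroxy-3,3,6-trimethoxy-4-(prop-2-en-1-yl)cyclohexa-1,5-dien-1-yl]-7-methoxy-2H-chromen-2-one, via diisopropyl borate ester 6 (not isolated)
Conditions: allyldiisopropoxyborane (1.5 equiv), 3,3′-dibromo-1,1′-bi-2-naphthol (15 mol%, the enantiomer that furnishes (R)-7), PhCF3–toluene 3:1, −35 °C; pH 7 phosphate buffer work-up
Reagents that add atoms: allyldiisopropoxyborane, C=CCB(OC(C)C)OC(C)C
Why: Chiral-diol-catalysed allylboration of a ketone: the diol exchanges one isopropoxy group on boron, and the resulting more Lewis-acidic mixed boronate binds the C4′ carbonyl oxygen and transfers the allyl group through a closed six-membered chair transition state with allylic transposition. The closest known reaction type is the allylboration of aryl, alkyl and conjugated alkenyl ketones to tertiary homoallylic alcohols catalysed by 3,3′-disubstituted binaphthols. No ring is closed. The new stereocentre C4′ is set by the catalyst: the binaphthyl pocket selects the carbonyl face, and the large steric difference between the flanking carbons (quaternary ketal carbon C3′ against planar vinylic CH C5′) fixes their places in the chair, so that, with the required diol enantiomer, allyl should be delivered to the Si face of C4′ (priorities O > C3′ > C5′) and the carbinol is (R). The step needs 1,2-addition in preference to 1,4- or 1,6-addition to the dienone and to attack on the lactone; the closed boron transition state reaches only the carbonyl carbon, and esters do not react with allylboronates. The C4′ carbonyl is the only ketone of 5, so no regiochemical choice arises, and its deactivation as a vinylogous ester (C6′ methoxy) is offset by the two electron-withdrawing methoxy groups on C3′. The same two methoxy groups disfavour ionisation of the new tertiary allylic C4′–O bond, and borate 6 is hydrolysed at pH 7 so that the acid-labile dienol ether survives.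

Step 4
Reactants: 7 3-[(4R)-4-hydroxy-3,3,6-trimethoxy-4-(prop-2-en-1-yl)cyclohexa-1,5-dien-1-yl]-7-methoxy-2H-chromen-2-one
Product: 8 3-[(4R)-4-hydroxy-3,3,6-trimethoxy-4-(3-methylbut-2-en-1-yl)cyclohexa-1,5-dien-1-yl]-7-methoxy-2H-chromen-2-one
Conditions: second-generation Grubbs catalyst RuCl2(=CHPh)(PCy3)(H2IMes) (5 mol%), 2-methylbut-2-ene–CH2Cl2 1:1, 35 °C; chromatography on triethylamine-deactivated silica
Reagents that add atoms: 2-methylbut-2-ene, CC=C(C)C
Why: Olefin cross-metathesis of the monosubstituted allyl alkene with 2-methylbut-2-ene exchanges the terminal methylene for an isopropylidene group, the standard allyl-to-prenyl conversion, also next to quaternary carbons. The trisubstituted ring alkenes, the ring enol ether and the coumarin alkene are too hindered or too electron-poor to engage, and the C4′ stereocentre is not touched.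

Step 5
Reactants: 8 3-[(4R)-4-hydroxy-3,3,6-trimethoxy-4-(3-methylbut-2-en-1-yl)cyclohexa-1,5-dien-1-yl]-7-methoxy-2H-chromen-2-one
Product: 10 3-[(4R)-4-hydroxy-4-(3-methylbut-2-en-1-yl)-3,6-dioxocyclohex-1-en-1-yl]-7-methoxy-2H-chromen-2-one, via keto ketal 9 (not isolated)
Conditions: 1 M HCl (aq.)–THF 1:4, 0 °C to rt; quench with pH 7 buffer, no basic wash
Reagents that add atoms: water, O
Why: Acid hydrolysis: C-protonation of the C5′=C6′ enol ether and capture by water should give ketone 9, after which the C3′ dimethyl ketal is hydrolysed to the second ketone. Loss of the C4′ hydroxyl is disfavoured because positive charge developing at C4′ is destabilised first by the adjacent ketal and then by the adjacent C3′ carbonyl, and base is avoided throughout; the stereocentre is not involved.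

## Compound list

1 | 4-bromo-2,5-dimethoxyphenol | COc1cc(Br)c(OC)cc1O | starting material
2 | 3-bromo-7-methoxy-2H-chromen-2-one | COc1ccc2cc(Br)c(=O)oc2c1 | starting material
3 | 2,5-dimethoxy-4-(4,4,5,5-tetramethyl-1,3,2-dioxaborolan-2-yl)phenol | COc1cc(B2OC(C)(C)C(C)(C)O2)c(OC)cc1O | intermediate
4 | 3-(4-hydroxy-2,5-dimethoxyphenyl)-7-methoxy-2H-chromen-2-one | COc1ccc2cc(-c3cc(OC)c(O)cc3OC)c(=O)oc2c1 | intermediate
5 | 7-methoxy-3-(3,3,6-trimethoxy-4-oxocyclohexa-1,5-dien-1-yl)-2H-chromen-2-one | COc1ccc2cc(C3=CC(OC)(OC)C(=O)C=C3OC)c(=O)oc2c1 | intermediate
6 | (1R)-2,2,5-trimethoxy-4-(7-methoxy-2-oxo-2H-chromen-3-yl)-1-(prop-2-en-1-yl)cyclohexa-3,5-dien-1-yl dipropan-2-yl borate | COc1ccc2cc(C3=CC(OC)(OC)[C@@](OB(OC(C)C)OC(C)C)(CC=C)C=C3OC)c(=O)oc2c1 | intermediate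
7 | 3-[(4R)-4-hydroxy-3,3,6-trimethoxy-4-(prop-2-en-1-yl)cyclohexa-1,5-dien-1-yl]-7-methoxy-2H-chromen-2-one | COc1ccc2cc(C3=CC(OC)(OC)[C@@](O)(CC=C)C=C3OC)c(=O)oc2c1 | intermediate
8 | 3-[(4R)-4-hydroxy-3,3,6-trimethoxy-4-(3-methylbut-2-en-1-yl)cyclohexa-1,5-dien-1-yl]-7-methoxy-2H-chromen-2-one | COc1ccc2cc(C3=CC(OC)(OC)[C@@](O)(CC=C(C)C)C=C3OC)c(=O)oc2c1 | intermediate
9 | 3-[(4R)-4-hydroxy-3,3-dimethoxy-4-(3-methylbut-2-en-1-yl)-6-oxocyclohex-1-en-1-yl]-7-methoxy-2H-chromen-2-one | COc1ccc2cc(C3=CC(OC)(OC)[C@@](O)(CC=C(C)C)CC3=O)c(=O)oc2c1 | intermediate
10 | 3-[(4R)-4-hydroxy-4-(3-methylbut-2-en-1-yl)-3,6-dioxocyclohex-1-en-1-yl]-7-methoxy-2H-chromen-2-one | COc1ccc2cc(C3=CC(=O)[C@@](O)(CC=C(C)C)CC3=O)c(=O)oc2c1 | target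

## Step count and least certain steps

Total step count: 5. Longest linear sequence: 5 steps (from 1 or 2 to 10).

**Step 3 (key step).** Facial discrimination may be poor, because no ketone of this dienone type has been matched to the catalyst pocket. Addition may also be slow at a carbonyl that receives electron density from the C6′ methoxy group. Lewis-acidic boron species could ionise the new tertiary allylic C–O bond and erase the stereocentre. Fallback: setting out from 5, allylmagnesium bromide in THF at −78 °C should give the racemic carbinol, that is 7 together with its enantiomer 3-[(4S)-4-hydroxy-3,3,6-trimethoxy-4-(prop-2-en-1-yl)cyclohexa-1,5-dien-1-yl]-7-methoxy-2H-chromen-2-one F1. Preparative chromatography on a chiral stationary phase (amylose carbamate type, eluent containing a trace of triethylamine) separates the two, and the route is rejoined at 7.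

**Step 5.** Water may be lost across C4′–C5′ during cleavage of the C3′ ketal, which is deactivated by the enone and needs stronger acid than the enol ether; this collapse would give the achiral quinone. A 1,2-shift of the prenyl group to the C3′ oxocarbenium ion is a second acid-driven failure mode. Fallback: setting out from 8, the tertiary hydroxyl is masked before any acid is applied. Triethylsilyl triflate and 2,6-lutidine in CH2Cl2 at −78 °C should give the silyl ether 7-methoxy-3-[(4R)-3,3,6-trimethoxy-4-(3-methylbut-2-en-1-yl)-4-(triethylsilyloxy)cyclohexa-1,5-dien-1-yl]-2H-chromen-2-one F2, whose oxygen is a poorer leaving group under acid. The same aqueous acid then unveils both ketones to give 7-methoxy-3-[(4R)-4-(3-methylbut-2-en-1-yl)-3,6-dioxo-4-(triethylsilyloxy)cyclohex-1-en-1-yl]-2H-chromen-2-one F3. Pyridine-buffered HF·pyridine in THF at 0 °C removes the silyl group, and the route is rejoined at 10.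

**Step 2.** The alcohol may be captured at the aryl-bearing para carbon C1′ instead of C3′, and the dienone may dimerise by cycloaddition on concentration. Fallback: setting out from 4, NaIO4 in aqueous methanol at 0 °C effects demethylative oxidation to the ortho-quinone 4-methoxy-5-(7-methoxy-2-oxo-2H-chromen-3-yl)cyclohexa-3,5-diene-1,2-dione F4. Trimethyl orthoformate in methanol with catalytic TsOH should then ketalise the C3′ carbonyl, the one that is not part of the vinylogous ester, and the route is rejoined at 5.

**Step 1.** The electron-rich phenolic boronate 3 may undergo protodeboronation before transmetalation, and the lactone may open under aqueous base. Fallback: setting out from 2, coupling with commercial (2,5-dimethoxyphenyl)boronic acid (Pd(PPh3)4, Na2CO3, DME–water, 80 °C) should give 3-(2,5-dimethoxyphenyl)-7-methoxy-2H-chromen-2-one F5. N-Bromosuccinimide in MeCN brominates the dimethoxyarene para to the biaryl bond to give 3-(4-bromo-2,5-dimethoxyphenyl)-7-methoxy-2H-chromen-2-one F6. Miyaura borylation (B2pin2, KOAc, PdCl2(dppf), dioxane) gives 3-[2,5-dimethoxy-4-(4,4,5,5-tetramethyl-1,3,2-dioxaborolan-2-yl)phenyl]-7-methoxy-2H-chromen-2-one F7, which is oxidised in the same flask with NaBO3·4H2O in THF–water, and the route is rejoined at 4.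

## Further compounds

F1 | step 3 | 3-[(4S)-4-hydroxy-3,3,6-trimethoxy-4-(prop-2-en-1-yl)cyclohexa-1,5-dien-1-yl]-7-methoxy-2H-chromen-2-one | COc1ccc2cc(C3=CC(OC)(OC)[C@](O)(CC=C)C=C3OC)c(=O)oc2c1
F2 | step 5 | 7-methoxy-3-[(4R)-3,3,6-trimethoxy-4-(3-methylbut-2-en-1-yl)-4-(triethylsilyloxy)cyclohexa-1,5-dien-1-yl]-2H-chromen-2-one | COc1ccc2cc(C3=CC(OC)(OC)[C@@](O[Si](CC)(CC)CC)(CC=C(C)C)C=C3OC)c(=O)oc2c1
F3 | step 5 | 7-methoxy-3-[(4R)-4-(3-methylbut-2-en-1-yl)-3,6-dioxo-4-(triethylsilyloxy)cyclohex-1-en-1-yl]-2H-chromen-2-one | COc1ccc2cc(C3=CC(=O)[C@@](O[Si](CC)(CC)CC)(CC=C(C)C)CC3=O)c(=O)oc2c1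
F4 | step 2 | 4-methoxy-5-(7-methoxy-2-oxo-2H-chromen-3-yl)cyclohexa-3,5-diene-1,2-dione | COC1=CC(=O)C(=O)C=C1c1cc2ccc(OC)cc2oc1=O
F5 | step 1 | 3-(2,5-dimethoxyphenyl)-7-methoxy-2H-chromen-2-one | COc1ccc2cc(-c3cc(OC)ccc3OC)c(=O)oc2c1
F6 | step 1 | 3-(4-bromo-2,5-dimethoxyphenyl)-7-methoxy-2H-chromen-2-one | COc1ccc2cc(-c3cc(OC)c(Br)cc3OC)c(=O)oc2c1
F7 | step 1 | 3-[2,5-dimethoxy-4-(4,4,5,5-tetramethyl-1,3,2-dioxaborolan-2-yl)phenyl]-7-methoxy-2H-chromen-2-one | COc1ccc2cc(-c3cc(OC)c(B4OC(C)(C)C(C)(C)O4)cc3OC)c(=O)oc2c1
A1 | alternative 1 | 3-[5-hydroxy-2-methoxy-4-(3-methylbut-2-en-1-yl)phenyl]-7-methoxy-2H-chromen-2-one | COc1ccc2cc(-c3cc(O)c(CC=C(C)C)cc3OC)c(=O)oc2c1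
A2 | alternative 1 | 3-[(4R)-4-hydroxy-6-methoxy-4-(3-methylbut-2-en-1-yl)-3-oxocyclohexa-1,5-dien-1-yl]-7-methoxy-2H-chromen-2-one | COc1ccc2cc(C3=CC(=O)[C@@](O)(CC=C(C)C)C=C3OC)c(=O)oc2c1
A3 | alternative 2 | 2-[(2R,4R)-2-tert-butyl-4-(3-methylbut-2-en-1-yl)-5-oxo-1,3-dioxolan-4-yl]acetic acid | O=C1O[C@H](C(C)(C)C)O[C@]1(CC=C(C)C)CC(=O)O
A4 | alternative 2 | (4R)-4-hydroxy-1-(7-methoxy-2-oxo-2H-chromen-3-yl)-4-(3-methylbut-2-en-1-yl)hexane-1,2,5-trione | COc1ccc2cc(C(=O)C(=O)C[C@](O)(CC=C(C)C)C(C)=O)c(=O)oc2c1
A5 | alternative 3 | 3-[3,3-dimethoxy-4-(methoxymethoxy)-6-oxocyclohexa-1,4-dien-1-yl]-7-methoxy-2H-chromen-2-one | COCOC1=CC(=O)C(c2cc3ccc(OC)cc3oc2=O)=CC1(OC)OC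
A6 | alternative 3 | 3-[(6R)-6-hydroxy-3,3-dimethoxy-4-(methoxymethoxy)-6-(2-methylbut-3-en-2-yl)cyclohexa-1,4-dien-1-yl]-7-methoxy-2H-chromen-2-one | O[C@@]1(C(C)(C)C=C)C=C(OCOC)C(OC)(OC)C=C1c1cc2ccc(OC)cc2oc1=O
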